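**Retrosynthetic overview**

- Target numbering: C1 is the quaternary carbinol carbon carrying C7H2OBz, C2 is CH(OBz), C3=C4 is the alkene, C5 and C6 are CH(OH). The strategy rests on the chain C7–C1(O)–C2–C3=C4 inside the six-membered carbocycle: with C7 as a carboxyl it is a γ,δ-unsaturated α-alkoxy acid, the retron of an ester enolate Claisen shift, and O1/O6 are cis, so one acetonide can span them.
- Disconnecting C1–C2 and reconnecting C4 to the carboxyl oxygen gives a 2,3-O-isopropylidene-4-O-silyl-D-mannono-1,5-lactone with an (E)-CH=CH–OPMB group on C5. Mannose C1–C6 become C7, C1, C6, C5, C4, C3; the added enol ether carbon becomes C2.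
- The lactone is made from D-mannose through a pyranose whose lactol is masked as a fluoride-labile silyl glycoside, because a methyl glycoside could not be hydrolysed once the enol ether and acetonide are present. The (E)-enol ether comes from Takai iodo-olefination and stereoretentive copper-catalysed C–O coupling rather than an E/Z-unselective Wittig reaction.
- Only the carbocycle is built (step 10); the pyranose and acetal rings are scaffolding. Endgame: acid to C7 alcohol, PMB removal, benzoylation of O2 and O7, acidic release of O1, O5 and O6.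

Key step: step 10

Remark on the chemistry: silyl glycosides 5–13 are drawn as α anomers; the β anomer would serve equally, since mannose C1 ends as the lactone carbonyl of 15. "Mannose C-n" locants refer to the sugar, plain locants from step 10 onward to the target numbering above.

**Route**

Step 1
Reactants: 1 D-mannose; 2 2-methoxypropene
Product: 3 2,3:4,6-di-O-isopropylidene-α-D-mannopyranose
Conditions: 2 (2.5 equiv), TsOH·H2O (cat.), DMF, 0 °C
Reagents that add atoms: 2-methoxypropene, COC(C)=C
Why: Kinetic acid-catalysed acetalisation with an enol ether traps the pyranose form, tying O4/O6 into a dioxane and the cis O2/O3 pair into a dioxolane and leaving only the anomeric hydroxyl free; no stereocentre is touched.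

Step 2
Reactants: 3 2,3:4,6-di-O-isopropylidene-α-D-mannopyranose; 4 tert-butyldimethylsilyl chloride
Product: 5 tert-butyldimethylsilyl 2,3:4,6-di-O-isopropylidene-α-D-mannopyranoside
Conditions: 4, imidazole, DMF, rt
Reagents that add atoms: tert-butyldimethylsilyl chloride, CC(C)(C)[Si](C)(C)Cl
Why: Silyl ether formation at the only free hydroxyl masks the lactol as a base-stable, fluoride-labile silyl glycoside that can later be opened without acid.

Step 3
Reactants: 5 tert-butyldimethylsilyl 2,3:4,6-di-O-isopropylidene-α-D-mannopyranoside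
Product: 6 tert-butyldimethylsilyl 2,3-O-isopropylidene-α-D-mannopyranoside (4,6-diol)
Conditions: AcOH–H2O (7:3), rt
Reagents that add atoms: none
Why: Selective acetal hydrolysis: the trans-fused six-membered 4,6-acetal is cleaved much faster than the cis-fused 2,3-dioxolane, and the anomeric silyl ether, whose oxygen is weakly basic, should survive dilute acetic acid.

Step 4
Reactants: 6 tert-butyldimethylsilyl 2,3-O-isopropylidene-α-D-mannopyranoside
Product: 7 tert-butyldimethylsilyl 2,3-O-isopropylidene-α-D-manno-hexodialdo-1,5-pyranoside (C6 aldehyde, O4–H free)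
Conditions: TEMPO (cat.), PhI(OAc)2, CH2Cl2, rt
Reagents that add atoms: none
Why: Nitroxyl-catalysed oxidation is selective for the primary alcohol over the secondary O4–H and stops at the aldehyde in dry solvent; the conditions are not basic, so mannose C5 should not epimerise.

Step 5
Reactants: 7 the C6 aldehyde; 8 iodoform
Product: 9 tert-butyldimethylsilyl (E)-6,7-dideoxy-7-iodo-2,3-O-isopropylidene-α-D-manno-hept-6-enopyranoside (O4–H free)
Conditions: CrCl2 (excess), 8, THF–1,4-dioxane, 0 °C → rt
Reagents that add atoms: iodoform, IC(I)I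
Why: Takai iodo-olefination with the geminal dichromium reagent from CHI3 should give the (E)-vinyl iodide preferentially and tolerates the free hydroxyl; any Z isomer is to be removed by chromatography because this geometry later sets C2.

Step 6
Reactants: 9 the (E)-vinyl iodide; 10 tert-butyldimethylsilyl trifluoromethanesulfonate
Product: 11 tert-butyldimethylsilyl (E)-4-O-(tert-butyldimethylsilyl)-6,7-dideoxy-7-iodo-2,3-O-isopropylidene-α-D-manno-hept-6-enopyranoside
Conditions: 10, 2,6-lutidine, CH2Cl2, −78 → 0 °C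
Reagents that add atoms: tert-butyldimethylsilyl trifluoromethanesulfonate, CC(C)(C)[Si](C)(C)OS(=O)(=O)C(F)(F)F
Why: Silyl triflate/2,6-lutidine silylation of the hindered secondary O4–H, placed after the olefination so that no enolisable aldehyde meets the silylating agent.

Step 7
Reactants: 11 the bis-silylated (E)-vinyl iodide; 12 4-methoxybenzyl alcohol
Product: 13 tert-butyldimethylsilyl (E)-4-O-(tert-butyldimethylsilyl)-6-deoxy-2,3-O-isopropylidene-7-O-(4-methoxybenzyl)-α-D-manno-hept-6-enopyranoside (mannose C5 bears CH=CH–OPMB)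
Conditions: 12 (2 equiv), CuI (10 mol %), 3,4,7,8-tetramethyl-1,10-phenanthroline (20 mol %), Cs2CO3, toluene, 80 °C
Reagents that add atoms: 4-methoxybenzyl alcohol, COc1ccc(CO)cc1
Why: Ullmann-type copper-catalysed C–O coupling of a vinyl iodide with a primary alcohol proceeds with retention of alkene geometry, so the (E)-enol ether is obtained without an alkoxymethylene Wittig step; silyl ethers and the acetonide tolerate Cs2CO3 in toluene.

Step 8
Reactants: 13 the (E)-enol ether silyl glycoside
Product: 14 (E)-4-O-(tert-butyldimethylsilyl)-6-deoxy-2,3-O-isopropylidene-7-O-(4-methoxybenzyl)-D-manno-hept-6-enopyranose (lactol)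
Conditions: Bu4NF, AcOH (1:1), THF, −20 → 0 °C
Reagents that add atoms: none
Why: Buffered fluoride desilylation is selective for the anomeric silyl ether because the hemiacetal oxygen is a much better leaving group from silicon than the hindered secondary O4; no acid is involved, so the enol ether and acetonide persist.

Step 9
Reactants: 14 the lactol
Product: 15 (E)-4-O-(tert-butyldimethylsilyl)-6-deoxy-2,3-O-isopropylidene-7-O-(4-methoxybenzyl)-D-manno-hept-6-enono-1,5-lactone
Conditions: Dess–Martin periodinane, pyridine, CH2Cl2, 0 °C → rt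
Reagents that add atoms: none
Why: Dess–Martin oxidation of a lactol to the δ-lactone, buffered with pyridine so that the acid-sensitive enol ether and the 4-methoxybenzyl group survive.

Step 10
Reactants: 15 the δ-lactone; 4 tert-butyldimethylsilyl chloride
Product: 18 5-O-(tert-butyldimethylsilyl)-1,6-O-isopropylidene-2-O-(4-methoxybenzyl)-1,2,5,6-tetrahydroxycyclohex-3-ene-1-carboxylic acid (carboxyl and O2 and O5 on one ring face; O1 and O6 on the other), via cyclic silyl ketene acetal 16 (not isolated), via silyl ester 17 (not isolated)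
Conditions: 4 (3 equiv), KN(SiMe3)2 (added last), THF–DMPU, −78 °C → rt; toluene, 105 °C; AcOH–THF–H2O, rt
Reagents that add atoms: none
Why: Deprotonation at mannose C2 with the chlorosilane already present gives the cyclic silyl ketene acetal 16, in which C2=C1(OSi)–O5–C5–C6=C7 is the 1,5-diene of an Ireland–Claisen rearrangement; the closest known reaction types are the ester enolate Claisen shift of 6-alkenyl δ-lactones to cyclohex-3-enecarboxylic acids and that of glycal esters, which also carry oxygen on the allyl terminus. The cyclohexene (mannose C2–C3–C4–C5=C6–C7) closes in the [3,3] shift itself through a boat transition state, the only one the six-membered ketene acetal allows, the C2–C7 bond forming as the C5–O5 bond breaks. C1 is set by suprafacial chirality transfer from mannose C5: the vinyl group lies on the β face, so C7 bonds to that face of C2, which places the carboxyl cis to O5 and keeps O1 cis to O6 inside the acetonide. C2 is set by the E geometry of the enol ether, whose oxygen points away from the boat and ends trans to O1. The step needs O-silylation to outrun loss of the mannose C3 oxygen from the enolate; the cis-fused acetonide holds that C–O bond near the enolate plane, out of alignment for elimination, and the enolate is trapped as it forms. Dilute acetic acid then cleaves only the silyl ester 17 to the acid 18.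

Step 11
Reactants: 18 the cyclohexenecarboxylic acid
Product: 19 [5-O-(tert-butyldimethylsilyl)-1,6-O-isopropylidene-2-O-(4-methoxybenzyl)-1,2,5,6-tetrahydroxycyclohex-3-en-1-yl]methanol (C7 primary alcohol)
Conditions: LiAlH4, THF, 0 → 50 °C
Reagents that add atoms: none
Why: LiAlH4 reduction of the α-quaternary carboxylic acid to the primary alcohol; silyl ether, acetonide, benzylic ether and the isolated alkene are inert to hydride.

Step 12
Reactants: 19 the C7 alcohol
Product: 20 5-O-(tert-butyldimethylsilyl)-1,6-O-isopropylidene C2,C7-diol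
Conditions: DDQ, CH2Cl2–pH 7 buffer, 0 °C → rt
Reagents that add atoms: none
Why: Oxidative cleavage of the 4-methoxybenzyl ether by DDQ in wet, buffered solvent, where water rather than the neighbouring C7 hydroxyl captures the benzylic oxocarbenium ion; silyl ether and acetonide are unaffected.

Step 13
Reactants: 20 the C2,C7-diol; 21 benzoyl chloride
Product: 22 2-O,7-O-dibenzoyl-5-O-(tert-butyldimethylsilyl)-1,6-O-isopropylidene derivative of the target
Conditions: 21 (3 equiv), pyridine, DMAP (cat.), CH2Cl2, 0 °C → rt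
Reagents that add atoms: benzoyl chloride, O=C(Cl)c1ccccc1
Why: DMAP-catalysed esterification with the acid chloride acylates the only two free hydroxyls (primary C7–OH and allylic C2–OH); O1 and O6 are locked in the acetonide and O5 is silylated, so no regiochemical choice arises.

Step 14
Reactants: 22 the protected dibenzoate
Product: 23 target, [(1S,2S,5R,6S)-2-(benzoyloxy)-1,5,6-trihydroxycyclohex-3-en-1-yl]methyl benzoate
Conditions: CF3CO2H–H2O (9:1), 0 °C
Reagents that add atoms: none
Why: Acid-catalysed hydrolysis removes the isopropylidene acetal and the silyl ether in one operation; benzoates are stable to aqueous trifluoroacetic acid and acyl migration is slow under acid, so the 2,7-dibenzoate pattern should be kept.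

**Compound list**

1 | D-mannose | OC[C@H]1OC(O)[C@@H](O)[C@@H](O)[C@@H]1O | starting material
2 | 2-methoxypropene | COC(C)=C | starting material
3 | 2,3:4,6-di-O-isopropylidene-α-D-mannopyranose | O[C@@H]1[C@H]2OC(C)(C)O[C@H]2[C@@H]2OC(C)(C)OC[C@H]2O1 | intermediate
4 | tert-butyldimethylsilyl chloride | CC(C)(C)[Si](C)(C)Cl | starting material
5 | tert-butyldimethylsilyl 2,3:4,6-di-O-isopropylidene-α-D-mannopyranoside | CC(C)(C)[Si](C)(C)O[C@@H]1[C@H]2OC(C)(C)O[C@H]2[C@@H]2OC(C)(C)OC[C@H]2O1 | intermediate
6 | tert-butyldimethylsilyl 2,3-O-isopropylidene-α-D-mannopyranoside | CC(C)(C)[Si](C)(C)O[C@@H]1[C@H]2OC(C)(C)O[C@H]2[C@H](O)[C@@H](CO)O1 | intermediate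
7 | tert-butyldimethylsilyl 2,3-O-isopropylidene-α-D-manno-hexodialdo-1,5-pyranoside | CC(C)(C)[Si](C)(C)O[C@@H]1[C@H]2OC(C)(C)O[C@H]2[C@H](O)[C@@H](C=O)O1 | intermediate
8 | iodoform | IC(I)I | starting material
9 | tert-butyldimethylsilyl (E)-6,7-dideoxy-7-iodo-2,3-O-isopropylidene-α-D-manno-hept-6-enopyranoside | CC(C)(C)[Si](C)(C)O[C@@H]1[C@H]2OC(C)(C)O[C@H]2[C@H](O)[C@@H](/C=C/I)O1 | intermediate
10 | tert-butyldimethylsilyl trifluoromethanesulfonate | CC(C)(C)[Si](C)(C)OS(=O)(=O)C(F)(F)F | starting material
11 | tert-butyldimethylsilyl (E)-4-O-(tert-butyldimethylsilyl)-6,7-dideoxy-7-iodo-2,3-O-isopropylidene-α-D-manno-hept-6-enopyranoside | CC(C)(C)[Si](C)(C)O[C@@H]1[C@H]2OC(C)(C)O[C@H]2[C@H](O[Si](C)(C)C(C)(C)C)[C@@H](/C=C/I)O1 | intermediate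
12 | 4-methoxybenzyl alcohol | COc1ccc(CO)cc1 | starting material
13 | tert-butyldimethylsilyl (E)-4-O-(tert-butyldimethylsilyl)-6-deoxy-2,3-O-isopropylidene-7-O-(4-methoxybenzyl)-α-D-manno-hept-6-enopyranoside | CC(C)(C)[Si](C)(C)O[C@@H]1[C@H]2OC(C)(C)O[C@H]2[C@H](O[Si](C)(C)C(C)(C)C)[C@@H](/C=C/OCc2ccc(OC)cc2)O1 | intermediate
14 | (E)-4-O-(tert-butyldimethylsilyl)-6-deoxy-2,3-O-isopropylidene-7-O-(4-methoxybenzyl)-D-manno-hept-6-enopyranose (lactol, anomer mixture) | OC1[C@H]2OC(C)(C)O[C@H]2[C@H](O[Si](C)(C)C(C)(C)C)[C@@H](/C=C/OCc2ccc(OC)cc2)O1 | intermediate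
15 | (E)-4-O-(tert-butyldimethylsilyl)-6-deoxy-2,3-O-isopropylidene-7-O-(4-methoxybenzyl)-D-manno-hept-6-enono-1,5-lactone | O=C1O[C@H](/C=C/OCc2ccc(OC)cc2)[C@@H](O[Si](C)(C)C(C)(C)C)[C@@H]2OC(C)(C)O[C@H]12 | intermediate
16 | cyclic silyl ketene acetal of 15 (mannose C1=C2, 1-O-silyl; C3, C4, C5 and the (E)-enol ether as in 15) | CC(C)(C)[Si](C)(C)OC1=C2OC(C)(C)O[C@H]2[C@H](O[Si](C)(C)C(C)(C)C)[C@@H](/C=C/OCc2ccc(OC)cc2)O1 | intermediate
17 | tert-butyldimethylsilyl ester of acid 18 | CC(C)(C)[Si](C)(C)OC(=O)[C@@]1(OC2(C)C)[C@@H](OCc3ccc(OC)cc3)C=C[C@@H](O[Si](C)(C)C(C)(C)C)[C@@H]1O2 | intermediate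
18 | 5-O-(tert-butyldimethylsilyl)-1,6-O-isopropylidene-2-O-(4-methoxybenzyl)-1,2,5,6-tetrahydroxycyclohex-3-ene-1-carboxylic acid (carboxyl, O2, O5 on one face; O1, O6 on the other) | OC(=O)[C@@]1(OC2(C)C)[C@@H](OCc3ccc(OC)cc3)C=C[C@@H](O[Si](C)(C)C(C)(C)C)[C@@H]1O2 | intermediate
19 | C7 primary alcohol from 18 (same ring substituents and configuration) | OC[C@@]1(OC2(C)C)[C@@H](OCc3ccc(OC)cc3)C=C[C@@H](O[Si](C)(C)C(C)(C)C)[C@@H]1O2 | intermediate
20 | C2,C7-diol (5-O-silyl, 1,6-O-isopropylidene) | OC[C@@]1(OC2(C)C)[C@@H](O)C=C[C@@H](O[Si](C)(C)C(C)(C)C)[C@@H]1O2 | intermediate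
21 | benzoyl chloride | O=C(Cl)c1ccccc1 | starting material
22 | 2-O,7-O-dibenzoate (5-O-silyl, 1,6-O-isopropylidene) | O=C(OC[C@@]1(OC2(C)C)[C@@H](OC(=O)c3ccccc3)C=C[C@@H](O[Si](C)(C)C(C)(C)C)[C@@H]1O2)c1ccccc1 | intermediate
23 | [(1S,2S,5R,6S)-2-(benzoyloxy)-1,5,6-trihydroxycyclohex-3-en-1-yl]methyl benzoate | O=C(OC[C@@]1(O)[C@@H](OC(=O)c2ccccc2)C=C[C@@H](O)[C@@H]1O)c1ccccc1 | target

**Totals and risks**

Total step count: 14
Longest linear sequence: 14 steps (D-mannose to 23)

Steps most likely to fail:

1. Step 10. The allylic C5–O bond of 16 is vinylogously activated by the enol ether oxygen and may ionise before the concerted shift, or the enolate may lose the mannose C3 oxygen before it is silylated; either process would cost material or chirality transfer.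
 Fallback, setting out from vinyl iodide 11 and rejoining at diol 20: the oxygen at C2 is introduced after ring closure instead of being carried through it. Miyaura borylation of 11 (B2pin2, PdCl2(dppf), KOPh, toluene, 50 °C) would give, with retention, the bis-silylated (E)-vinylboronate F1. Buffered fluoride as in step 8 would give the lactol F2, and Dess–Martin oxidation the lactone F3. Enolisation–silylation as in step 10 would give the ketene acetal F4, which has no donor oxygen on its allyl terminus. F4 should rearrange through the same boat to the allylboronate silyl ester F5, with boron where the benzyloxy group stood. H2O2/NaOH would oxidise the C–B bond with retention and cleave the silyl ester to the hydroxy acid F6, and LiAlH4 would reduce F6 to 20.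

2. Step 7. Hot carbonate and alkoxide may strip the anomeric silyl group, or the coupling may stall or erode the alkene geometry.
 Fallback, setting out from aldehyde 7 and rejoining at enol ether 13: the boron variant of the Takai olefination (Cl2CHBpin, CrCl2, LiI, THF) would give the (E)-vinylboronate F7. Chan–Lam-type oxidative coupling with 12 (Cu(OAc)2, Et3N, 12 in excess, rt, air) would give the hydroxy enol ether F8 at room temperature with retention of geometry. Silylation of O4 (10, 2,6-lutidine, −78 °C) would give 13.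

3. Step 8. Fluoride may also attack or migrate the O4 silyl ether, so that the lactol is not released cleanly.
 Fallback, setting out from 13 and rejoining at lactone 15: excess Bu4NF (THF, rt) would remove both silyl groups to give the lactol diol F9. Ag2CO3 on Celite (benzene, reflux) oxidises lactols much faster than secondary alcohols and would give the hydroxy lactone F10. Immediate silylation of O4 (10, 2,6-lutidine, −78 °C) would give 15.

Further compounds
F1 | step 10 | tert-butyldimethylsilyl (E)-4-O-(tert-butyldimethylsilyl)-6,7-dideoxy-2,3-O-isopropylidene-7-(pinacolboryl)-α-D-manno-hept-6-enopyranoside | CC(C)(C)[Si](C)(C)O[C@@H]1[C@H]2OC(C)(C)O[C@H]2[C@H](O[Si](C)(C)C(C)(C)C)[C@@H](/C=C/B2OC(C)(C)C(C)(C)O2)O1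
F2 | step 10 | (E)-4-O-(tert-butyldimethylsilyl)-6,7-dideoxy-2,3-O-isopropylidene-7-(pinacolboryl)-D-manno-hept-6-enopyranose (lactol) | OC1[C@H]2OC(C)(C)O[C@H]2[C@H](O[Si](C)(C)C(C)(C)C)[C@@H](/C=C/B2OC(C)(C)C(C)(C)O2)O1
F3 | step 10 | (E)-4-O-(tert-butyldimethylsilyl)-6,7-dideoxy-2,3-O-isopropylidene-7-(pinacolboryl)-D-manno-hept-6-enono-1,5-lactone | O=C1[C@H]2OC(C)(C)O[C@H]2[C@H](O[Si](C)(C)C(C)(C)C)[C@@H](/C=C/B2OC(C)(C)C(C)(C)O2)O1
F4 | step 10 | cyclic silyl ketene acetal of F3 | CC(C)(C)[Si](C)(C)OC1=C2OC(C)(C)O[C@H]2[C@H](O[Si](C)(C)C(C)(C)C)[C@@H](/C=C/B2OC(C)(C)C(C)(C)O2)O1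
F5 | step 10 | tert-butyldimethylsilyl 5-O-(tert-butyldimethylsilyl)-1,6-O-isopropylidene-2-(pinacolboryl)-1,5,6-trihydroxycyclohex-3-ene-1-carboxylate (boron in the place of O2 of 17) | CC(C)(C)[Si](C)(C)OC(=O)[C@@]1(OC2(C)C)[C@@H](B3OC(C)(C)C(C)(C)O3)C=C[C@@H](O[Si](C)(C)C(C)(C)C)[C@@H]1O2
F6 | step 10 | 5-O-(tert-butyldimethylsilyl)-1,6-O-isopropylidene-1,2,5,6-tetrahydroxycyclohex-3-ene-1-carboxylic acid (O2–H free, configuration as 20) | OC(=O)[C@@]1(OC2(C)C)[C@@H](O)C=C[C@@H](O[Si](C)(C)C(C)(C)C)[C@@H]1O2
F7 | step 7 | tert-butyldimethylsilyl (E)-6,7-dideoxy-2,3-O-isopropylidene-7-(pinacolboryl)-α-D-manno-hept-6-enopyranoside (O4–H free) | CC(C)(C)[Si](C)(C)O[C@@H]1[C@H]2OC(C)(C)O[C@H]2[C@H](O)[C@@H](/C=C/B2OC(C)(C)C(C)(C)O2)O1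
F8 | step 7 | tert-butyldimethylsilyl (E)-6-deoxy-2,3-O-isopropylidene-7-O-(4-methoxybenzyl)-α-D-manno-hept-6-enopyranoside (O4–H free) | CC(C)(C)[Si](C)(C)O[C@@H]1[C@H]2OC(C)(C)O[C@H]2[C@H](O)[C@@H](/C=C/OCc2ccc(OC)cc2)O1
F9 | step 8 | (E)-6-deoxy-2,3-O-isopropylidene-7-O-(4-methoxybenzyl)-D-manno-hept-6-enopyranose (lactol, O4–H free) | OC1[C@H]2OC(C)(C)O[C@H]2[C@H](O)[C@@H](/C=C/OCc2ccc(OC)cc2)O1
F10 | step 8 | (E)-6-deoxy-2,3-O-isopropylidene-7-O-(4-methoxybenzyl)-D-manno-hept-6-enono-1,5-lactone (O4–H free) | O=C1[C@H]2OC(C)(C)O[C@H]2[C@H](O)[C@@H](/C=C/OCc2ccc(OC)cc2)O1
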